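The earlier runs and the new flask come from a simulation with constants of no real substance, and the scatter is random.

all flasks: left-handed substrate 0.50 M; right-handed substrate 0.50 M; free catalyst 10 mM
- alpha: reagent 1 M; the very flask that is asked about, followed so far
- flask: reagent 1.00 M; time 2.5 min
alpha run (percent of the left-handed substrate and right-handed substrate together charged)

| time / s | left-handed product / % | right-handed product / % |
|---|---|---|
| 10.0 | 4.8 | 0.5 |
| 20.0 | 10.3 | 0.8 |
| 30.0 | 15.8 | 2.1 |
| 40.0 | 17.5 | 0 |
| 50.0 | 23.0 | 2.2 |
| 60.0 | 25.7 | 0 |
| 80.0 | 32.3 | 1.0 |

(scatter of a reading: 1 percentage point)
- free catalyst is single-handed; left-handed substrate and right-handed substrate are mirror images of each other, charged as a racemate, each of them at the stated concentration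
- an excess is the difference of the two amounts in percent of their sum
- an excess is below zero if the other one leads
- excess of left-handed product over right-handed product in the product at 8.0 s
- excess of left-handed product over right-handed product in the product at 2.5 min
- part of the left-handed substrate and right-handed substrate charged together that has reacted at 2.5 min

At early times the alpha run looks like a plain resolution: at 10.0 s it holds 4.8 % left-handed product and 0.5 % right-handed product. With a scatter of 1 percentage point, the right-handed readings leave the excess loose, so I commit to no excess of my own.

Does the left-handed product stop at the left-handed charge? Write that smaller balance. Left-handed charge minus left-handed product is 32.5 % at 40.0 s and 17.7 % at 80.0 s. Yet the gain barely slows: 17.5 % up to 40.0 s, then 15 points more. I therefore set no ceiling there.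

What then follows the conversion? I take each product to use one reagent, and the reagent charge equals the two substrate charges together. The percent of reagent left is thus 100 minus both products. The last reading gives 0.304 /min. This k_r, the logarithm of reagent charged over reagent left, divided by the time, is a pseudo-first-order constant. The reading at 40.0 s gives 0.289 /min, close to it. Carried to 2.5 min, k_r gives me 53.2 % reacted.

The forecast gives excesses of 94 % at 8.0 s and 88 % at 2.5 min, and 46 % reacted, less than my conversion, with a first-order constant that “if anything, creeps upward”.

The flask gives excesses of 86.2 % at 8.0 s and 86.9 % at 2.5 min, and 52.6 % reacted.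

    free catalyst + left-handed substrate ⇌ catalyst intermediate A (K = 5.60 /M, k = 20.0 /M/s)
    free catalyst + right-handed substrate ⇌ catalyst intermediate B (K = 4.10 /M, k = 60.0 /M/s)
    reagent + catalyst intermediate A → free catalyst + left-handed product (k = 1.40 /M/s)
    reagent + catalyst intermediate B → free catalyst + right-handed product (k = 0.0990 /M/s)
    left-handed substrate ⇌ right-handed substrate (k = 0.0860 /s)
    reagent → decomposition product (k = 5.70 × 10⁻⁵ /s)
    reagent + free catalyst → spent catalyst (k = 0.00950 /M/s)

In the flask at 2.50 min, left-handed product and left-handed substrate together hold 71.8 % of the pair charged, above the 50.0 % charged as left-handed. The reagent left, 47 %, gives k_r = 0.302 /min.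

In a neighbouring flask, the same recipe with 0.0060 M free catalyst, k_r scaled to that charge is 0.182 /min, which gives 36.6 % reacted at 2.5 min. The computed result is 36.8 %.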